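## The problem

The target 26 consists of two identical arms, each a 9‑aryl‑1‑(2,6‑dihydroxyphenyl)nonan‑1‑one, joined by one biaryl bond. The two central rings are not equivalent. Ring A carries the chain on C1, hydroxyls on C3 and C4 and ring B on C5, so its biaryl carbon is flanked by an oxygen. Ring B carries the chain on C2′, next to its biaryl carbon C1′, and hydroxyls on C4′ and C5′. There is no stereocentre, and with only two ortho substituents the biaryl axis rotates freely. Every selectivity question is therefore one of regiochemistry, above all the meta relation of chain and aryl group on ring A.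

Eight phenolic hydroxyls are present: two catechols, which oxidise to ortho‑quinones in air or with any oxidant once free, and two 2‑acylresorcinols. They must stay masked until the last step. The two ketones sit between two ortho oxygens and cannot be made by Friedel–Crafts acylation of a resorcinol ether, which reacts at C4. They require a 2‑metalated 1,3‑dimethoxybenzene and an acyl donor at the end of each C9 chain.

The feature that opens the key step is the pattern of ring A. The carbons C2–C3–C4–C5 form a four‑carbon unit with oxygen on the two inner carbons and ring B on one terminus, and C1–C6 is a two‑carbon unit with the chain on one carbon. That is a 1‑aryl‑2,3‑dioxygenated butadiene plus an alkyne equivalent whose activating group sits on C6 and then leaves.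

## Retrosynthesis

**Unmasking.** The eight O–CH3 bonds of octamethyl ether 25 are cut last to give 26. Methyl is chosen for all eight because ring B brings its two ethers from the starting aldehyde, the resorcinol nucleophile is simplest as its dimethyl ether, and one Lewis acid clears everything. The forward step must cleave all ethers without harming the two ketones.

**Aryl ketones.** Both C(=O)–aryl bonds of 25 are cut to bis‑Weinreb amide 22 and two equivalents of 2,6‑dimethoxyphenyllithium 24, made from 1,3‑dimethoxybenzene 23. Carrying the ketones through the earlier steps would expose them to ylide, enolisation and silylation chemistry, so the chains travel as methyl esters. Amide 22 comes from diester 21, and 21 from catechol 20 by O‑methylation. Because the two arms are identical, each of these operations is done once on both ends. The forward addition must stop at the ketone.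

**Ring A (key cut).** In catechol 20 the bonds C1–C2 and C5–C6 of ring A are cut. This gives diene 10, a (Z)‑1‑aryl‑2,3‑bis(trimethylsilyloxy)butadiene that already holds ring B and its chain, and nitroalkene 17, which holds the other chain. The neighbouring cut through the biaryl bond is shorter on paper and is kept as the fallback. The cycloaddition cut is preferred because it builds the 1,2,3,5‑pattern of ring A from an acyclic piece instead of requiring a regiodefined 3‑halo‑4,5‑dioxygenated arene, and because the biaryl bond is never made by coupling; it is the aryl–vinyl bond already present in 10. The forward reaction passes through cycloadduct 18 and nitro diketone 19. It needs one regiochemical outcome (CH2 terminus of the diene to the chain‑bearing carbon of 17) and a way to remove HNO2 and two hydrogens. The oxidant is applied before the base: in 18 no acidic hydrogen flanks the nitro group, whereas in 19 the nitro group is β to a ketone.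

**Diene.** The two O–Si bonds of 10 are cut to 1‑aryl‑butane‑2,3‑dione 9, which can give only one bis‑enol ether. Dione 9 comes from keto ketal 8 by hydrolysis. The aryl–CH2 bond of 8 is cut to aryl bromide 6 and 3,3‑dimethoxybutan‑2‑one 7, a ketone with a single enolisable position. The forward α‑arylation must tolerate the methyl ester and stop after one arylation.

**Ring B chain.** The C8–C9 bond of the chain in 6 is cut, through alkene 5, to ylide 4 and 2‑bromo‑4,5‑dimethoxybenzaldehyde 3. Ylide 4 comes from phosphonium salt 2 and this from methyl 8‑bromooctanoate 1. The bromine that later serves the arylation is already in place, so the reduction of 5 must leave the C–Br bond alone.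

**Nitroalkene.** The C=C bond of 17 is cut, through mesylate 16 and nitro alcohol 15, to aldehyde 13 and nitromethane 14. Aldehyde 13 comes from methyl undec‑10‑enoate 11 through ozonide 12. The carbon of 14 becomes C6 of ring A.

## Roads not taken

**Alternative 1:** Ring B would be built by a (2+2+2) cyclotrimerisation. A 1,7‑diyne, 2‑ethynyl‑6‑methoxy‑4‑(oct‑7‑en‑1‑yl)phenyl prop‑2‑ynoate A2, and the diborylalkyne A3 would be joined with Cp*RuCl(cod) to give the benzo[c]chromenone A1.
- Merits: three C–C bonds form at once, the ester tether fixes the regiochemistry of ring B without doubt, and the two boryl groups are the future catechol oxygens.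
- Weak points for this target: A2 needs ring A already fully and correctly substituted, so the hard ring is bought or made by stepwise aromatic substitution. Aryl propiolates are labile, and the terminal alkene of the side chain can enter ruthenium‑catalysed ene–yne chemistry. After the key step the lactone carbonyl of A1 supplies only the first carbon of the ring B chain, and the octenyl group is one carbon short of the ring A chain, so the two arms must be finished by two different homologation sequences.
- Comparison: this road is better in bond count per step and in certainty of regiochemistry. The chosen plan sets against it that both C9 chains arrive complete and identical, so every step after the cycloaddition is a single twofold operation, and that ring A is made rather than presupposed.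

**Alternative 2:** Ring A would be closed between its two oxygenated carbons by an acyloin condensation (sodium, chlorotrimethylsilane) of the 2‑aryl‑4‑alkyladipate A5, giving the cyclic enediol bis‑silyl ether A4.
- Merits: six‑ring acyloin closure under these conditions is dependable, it has no regiochemical question, and it delivers the same enediol oxidation pattern that the cycloaddition gives.
- Weak points: A5 must itself be assembled by two C–C bond formations along a linear chain and carries two stereocentres that are then erased. Sodium forbids esters or ketones elsewhere, so both chains must travel as alkenes that are one carbon short and need later extension. A4 needs removal of four hydrogens to become aromatic, against two in the chosen plan, where the nitro group already stands for one unsaturation.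
- Comparison: this road is the more predictable ring closure. The chosen plan answers with convergence (two fragments of similar size joined in the ring‑forming step), with chains at the final oxidation level of an acyl donor, and with a shorter path to the aromatic ring.

**Alternative 3:** The bond between ring B and its chain would be made late. The 2‑arylphenol A7 and the keto aldehyde A8 would condense under BF3·OEt2, and the oxocarbenium ion would alkylate ring B para to a methoxy group to give the 6H‑benzo[c]chromene A6.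
- Merits: both aryl ketone arms are complete before the key step, the tether allows only the wanted position of ring B to react, and little would remain afterwards beyond C–O cleavage and demethylation.
- Weak points: A7 already contains the biaryl bond, so a cross‑coupling and a separately substituted ring A are still required. A phenol is a poor partner for hemiacetal formation, so Friedel–Crafts hydroxyalkylation ortho or para to the free hydroxyl and aldol reactions of A8 compete. The benzylic C–O bond of A6 must then be cleaved reductively beside two aryl ketones.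
- Comparison: in convergence and in the number of steps after the key step this road is better. The chosen plan has a longer end game, but each of its steps is standard, and it avoids a reductive C–O cleavage next to reducible ketones.

Key step: step 10

Assumption: methyl 8‑bromooctanoate is taken as the commercial form of the C8 bromo ester (it is one Fischer esterification from 8‑bromooctanoic acid), and the biaryl axis is treated as freely rotating, so no axial configuration is set.

## Steps

Step 1
Reactants: 1 methyl 8‑bromooctanoate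
Product: 2 (8‑methoxy‑8‑oxooctyl)triphenylphosphonium bromide
Conditions: PPh3, MeCN, reflux
Reagents that add atoms: triphenylphosphine, c1ccc(cc1)P(c1ccccc1)c1ccccc1
Why: SN2 quaternisation of triphenylphosphine by a primary alkyl bromide; the ester is inert.

Step 2
Reactants: 2 (8‑methoxy‑8‑oxooctyl)triphenylphosphonium bromide; 3 2‑bromo‑4,5‑dimethoxybenzaldehyde
Product: 5 methyl (Z)‑9‑(2‑bromo‑4,5‑dimethoxyphenyl)non‑8‑enoate, via phosphonium ylide 4 (not isolated)
Conditions: NaN(SiMe3)2, THF, −78 °C → 0 °C; then 3, −78 °C → rt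
Reagents that add atoms: none
Why: Wittig olefination with a non‑stabilised ylide generated by a hindered amide base at low temperature, which leaves the methyl ester untouched; the Z alkene is expected to predominate, and the geometry is irrelevant because the double bond is saturated in step 3.

Step 3
Reactants: 5 methyl (Z)‑9‑(2‑bromo‑4,5‑dimethoxyphenyl)non‑8‑enoate
Product: 6 methyl 9‑(2‑bromo‑4,5‑dimethoxyphenyl)nonanoate
Conditions: H2 (1 atm), 5% Pt/C, EtOAc, rt
Reagents that add atoms: none
Why: Heterogeneous catalytic hydrogenation; platinum on carbon saturates the disubstituted styrene C=C much faster than it cleaves an aryl C–Br bond (palladium would not be trusted here), and both alkene isomers converge on 6.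

Step 4
Reactants: 6 methyl 9‑(2‑bromo‑4,5‑dimethoxyphenyl)nonanoate; 7 3,3‑dimethoxybutan‑2‑one
Product: 8 methyl 9‑[2‑(3,3‑dimethoxy‑2‑oxobutyl)‑4,5‑dimethoxyphenyl]nonanoate
Conditions: Pd2(dba)3 (2 mol %), Xantphos (5 mol %), K3PO4, 7 (3 equiv), PhMe, 100 °C
Reagents that add atoms: none
Why: Palladium‑catalysed α‑arylation of a ketone enolate (Buchwald–Hartwig type); ketone 7 has a single enolisable methyl group, K3PO4 is mild enough for the methyl ester, and the ortho alkyl chain together with excess ketone disfavours a second arylation.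

Step 5
Reactants: 8 methyl 9‑[2‑(3,3‑dimethoxy‑2‑oxobutyl)‑4,5‑dimethoxyphenyl]nonanoate
Product: 9 methyl 9‑[2‑(2,3‑dioxobutyl)‑4,5‑dimethoxyphenyl]nonanoate
Conditions: TFA, H2O, CH2Cl2, 0 °C → rt
Reagents that add atoms: water, O
Why: Acid‑catalysed ketal hydrolysis; the α‑keto ketal ionises slowly and therefore gets trifluoroacetic acid, under which the methyl ester and aryl ethers are stable at room temperature; the dione is used at once.

Step 6
Reactants: 9 methyl 9‑[2‑(2,3‑dioxobutyl)‑4,5‑dimethoxyphenyl]nonanoate
Product: 10 methyl 9‑{2‑[(Z)‑2,3‑bis(trimethylsilyloxy)buta‑1,3‑dien‑1‑yl]‑4,5‑dimethoxyphenyl}nonanoate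
Conditions: TMSOTf (2.4 equiv), Et3N (4 equiv), Et2O, 0 °C → rt; pentane, filtration under argon, used crude
Reagents that add atoms: trimethylsilyl trifluoromethanesulfonate, C[Si](C)(C)OS(=O)(=O)C(F)(F)F
Why: Soft enolisation with a silyl triflate and an amine, as in the preparation of 2,3‑bis(trimethylsilyloxy)butadiene from biacetyl; each carbonyl has one enolisable neighbour (benzylic CH2 and CH3), so only one bis‑enol ether can form, and the Z geometry (aryl trans to the bulky C3 substituent) is the expected thermodynamic outcome for a benzyl ketone.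

Step 7
Reactants: 11 methyl undec‑10‑enoate
Product: 13 methyl 10‑oxodecanoate, via ozonide 12 (not isolated)
Conditions: O3, CH2Cl2, −78 °C; then PPh3, −78 °C → rt
Reagents that add atoms: ozone, [O-][O+]=O
Why: Ozonolysis of a terminal alkene with reductive cleavage of the secondary ozonide by triphenylphosphine; the ester is inert.

Step 8
Reactants: 13 methyl 10‑oxodecanoate; 14 nitromethane
Product: 15 methyl 10‑hydroxy‑11‑nitroundecanoate (racemic)
Conditions: MeNO2 (5 equiv), KOtBu (0.1 equiv), THF/tBuOH, 0 °C → rt
Reagents that add atoms: none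
Why: Henry (nitroaldol) addition of the nitronate to an aliphatic aldehyde under catalytic base; the new carbinol centre is racemic and is removed in step 9.

Step 9
Reactants: 15 methyl 10‑hydroxy‑11‑nitroundecanoate
Product: 17 methyl (E)‑11‑nitroundec‑10‑enoate, via mesylate 16 (not isolated)
Conditions: MsCl, Et3N, CH2Cl2, −10 °C → 0 °C
Reagents that add atoms: none
Why: Mesylation followed by E1cB elimination through the nitronate gives the conjugated nitroalkene, the E isomer being strongly favoured thermodynamically; short contact with the amine limits isomerisation to the allylic nitro compound.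

Step 10
Reactants: 10 methyl 9‑{2‑[(Z)‑2,3‑bis(trimethylsilyloxy)buta‑1,3‑dien‑1‑yl]‑4,5‑dimethoxyphenyl}nonanoate; 17 methyl (E)‑11‑nitroundec‑10‑enoate
Product: 20 methyl 9‑{2‑[2,3‑dihydroxy‑5‑(9‑methoxy‑9‑oxononyl)phenyl]‑4,5‑dimethoxyphenyl}nonanoate, via nitro cycloadduct 18 (not isolated), via nitro diketone 19 (not isolated)
Conditions: 17 (1.5 equiv), BHT (cat.), PhMe, 110 °C; then DDQ (1.05 equiv), 0 °C → rt; then DBU (3 equiv), 0 °C → rt; 1 M HCl work‑up under N2
Reagents that add atoms: none
Why: A normal‑electron‑demand, concerted but asynchronous (4+2) cycloaddition between the s‑cis diene 10 and nitroalkene 17 forms the C1–C2 and C5–C6 bonds of ring A; it belongs to the known Diels–Alder reactions of silyloxybutadienes with nitroalkenes used as alkyne equivalents. Ring A is closed by this intermolecular cycloaddition, both bonds in one step and without a tether. The one selectivity needed is regiochemical: the two silyloxy groups polarise the diene in opposite senses and largely cancel, so the aryl group decides, electronically (ortho rule for 1‑aryl dienes, larger HOMO coefficient at the remote CH2 terminus) and sterically, and this terminus bonds to the electrophilic, chain‑bearing β‑carbon of the nitroalkene. The Z enol ether keeps ring B on the outside of the s‑cis diene where it does not block the dienophile, and an E isomer would be unreactive instead of giving a wrong product. The three sp3 centres of 18 (chain and nitro trans from the E alkene, the aryl‑bearing carbon as an endo/exo mixture) need no control because all are erased. DDQ then oxidises the electron‑rich enediol bis‑silyl ether to 1,2‑diketone 19, the known oxidative unmasking of 1,2‑bis(silyloxy)alkenes with the silyl groups passing to the hydroquinone, which places the nitro group β to a ketone that has an acidic benzylic α‑hydrogen. DBU removes HNO2 by E1cB and the resulting cyclohexenedione tautomerises to the catechol, so the nitro group serves only as a traceless activating and directing group, and because the oxidant is consumed before the catechol appears, over‑oxidation to the ortho‑quinone is avoided. The acidic work‑up hydrolyses any O–Si bond that remains.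

Step 11
Reactants: 20 methyl 9‑{2‑[2,3‑dihydroxy‑5‑(9‑methoxy‑9‑oxononyl)phenyl]‑4,5‑dimethoxyphenyl}nonanoate
Product: 21 methyl 9‑{2‑[2,3‑dimethoxy‑5‑(9‑methoxy‑9‑oxononyl)phenyl]‑4,5‑dimethoxyphenyl}nonanoate
Conditions: MeI, K2CO3, DMF, rt, N2
Reagents that add atoms: iodomethane, CI
Why: Williamson O‑methylation of both catechol hydroxyls under carbonate, carried out under nitrogen to protect the catecholate from air; the methyl esters are stable to carbonate in DMF.

Step 12
Reactants: 21 methyl 9‑{2‑[2,3‑dimethoxy‑5‑(9‑methoxy‑9‑oxononyl)phenyl]‑4,5‑dimethoxyphenyl}nonanoate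
Product: 22 9‑{2‑[2,3‑dimethoxy‑5‑{9‑[methoxy(methyl)amino]‑9‑oxononyl}phenyl]‑4,5‑dimethoxyphenyl}‑N‑methoxy‑N‑methylnonanamide
Conditions: MeNHOMe·HCl (6 equiv), iPrMgCl (12 equiv), THF, −20 °C → 0 °C
Reagents that add atoms: N,O‑dimethylhydroxylamine hydrochloride, CNOC.Cl
Why: Direct aminolysis of both methyl esters by the chloromagnesium amide of N,O‑dimethylhydroxylamine (Weinreb amide formation); aryl methyl ethers are inert.

Step 13
Reactants: 22 9‑{2‑[2,3‑dimethoxy‑5‑{9‑[methoxy(methyl)amino]‑9‑oxononyl}phenyl]‑4,5‑dimethoxyphenyl}‑N‑methoxy‑N‑methylnonanamide; 23 1,3‑dimethoxybenzene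
Product: 25 9‑{2‑[5‑[9‑(2,6‑dimethoxyphenyl)‑9‑oxononyl]‑2,3‑dimethoxyphenyl]‑4,5‑dimethoxyphenyl}‑1‑(2,6‑dimethoxyphenyl)nonan‑1‑one, via 2,6‑dimethoxyphenyllithium 24 (not isolated)
Conditions: 23 (5 equiv), n‑BuLi (4.5 equiv), THF, 0 °C → rt; then 22, −78 °C → 0 °C; aq. NH4Cl
Reagents that add atoms: none
Why: Directed ortho‑lithiation of 1,3‑dimethoxybenzene at C2 between the two methoxy groups, then Weinreb ketone synthesis; the chelated tetrahedral intermediate prevents a second addition at each end.

Step 14
Reactants: 25 9‑{2‑[5‑[9‑(2,6‑dimethoxyphenyl)‑9‑oxononyl]‑2,3‑dimethoxyphenyl]‑4,5‑dimethoxyphenyl}‑1‑(2,6‑dimethoxyphenyl)nonan‑1‑one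
Product: 26 9‑{2‑[5‑[9‑(2,6‑dihydroxyphenyl)‑9‑oxononyl]‑2,3‑dihydroxyphenyl]‑4,5‑dihydroxyphenyl}‑1‑(2,6‑dihydroxyphenyl)nonan‑1‑one
Conditions: BBr3 (16 equiv), CH2Cl2, −78 °C → rt; then H2O, 0 °C, under N2
Reagents that add atoms: none
Why: Lewis‑acid cleavage of all eight aryl methyl ethers with boron tribromide; the ethers ortho to the carbonyl groups are assisted by chelation, and the saturated chains and ketones are inert.

## Compound list

1 | methyl 8‑bromooctanoate | COC(=O)CCCCCCCBr | starting material
2 | (8‑methoxy‑8‑oxooctyl)triphenylphosphonium bromide | COC(=O)CCCCCCC[P+](c1ccccc1)(c1ccccc1)c1ccccc1.[Br-] | intermediate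
3 | 2‑bromo‑4,5‑dimethoxybenzaldehyde | COc1cc(Br)c(C=O)cc1OC | starting material
4 | methyl 8‑(triphenyl‑λ5‑phosphanylidene)octanoate (ylide) | COC(=O)CCCCCCC=P(c1ccccc1)(c1ccccc1)c1ccccc1 | intermediate
5 | methyl (Z)‑9‑(2‑bromo‑4,5‑dimethoxyphenyl)non‑8‑enoate (E isomer carried along) | COC(=O)CCCCCC/C=C\c1cc(OC)c(OC)cc1Br | intermediate
6 | methyl 9‑(2‑bromo‑4,5‑dimethoxyphenyl)nonanoate | COC(=O)CCCCCCCCc1cc(OC)c(OC)cc1Br | intermediate
7 | 3,3‑dimethoxybutan‑2‑one | CC(=O)C(C)(OC)OC | starting material
8 | methyl 9‑[2‑(3,3‑dimethoxy‑2‑oxobutyl)‑4,5‑dimethoxyphenyl]nonanoate | COC(=O)CCCCCCCCc1cc(OC)c(OC)cc1CC(=O)C(C)(OC)OC | intermediate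
9 | methyl 9‑[2‑(2,3‑dioxobutyl)‑4,5‑dimethoxyphenyl]nonanoate | COC(=O)CCCCCCCCc1cc(OC)c(OC)cc1CC(=O)C(C)=O | intermediate
10 | methyl 9‑{2‑[(Z)‑2,3‑bis(trimethylsilyloxy)buta‑1,3‑dien‑1‑yl]‑4,5‑dimethoxyphenyl}nonanoate | COC(=O)CCCCCCCCc1cc(OC)c(OC)cc1/C=C(\O[Si](C)(C)C)C(=C)O[Si](C)(C)C | intermediate
11 | methyl undec‑10‑enoate | C=CCCCCCCCCC(=O)OC | starting material
12 | methyl 9‑(1,2,4‑trioxolan‑3‑yl)nonanoate (ozonide, racemic) | COC(=O)CCCCCCCCC1OCOO1 | intermediate
13 | methyl 10‑oxodecanoate | COC(=O)CCCCCCCCC=O | intermediate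
14 | nitromethane | C[N+](=O)[O-] | starting material
15 | methyl 10‑hydroxy‑11‑nitroundecanoate (racemic) | COC(=O)CCCCCCCCC(O)C[N+](=O)[O-] | intermediate
16 | methyl 10‑(methanesulfonyloxy)‑11‑nitroundecanoate (racemic) | COC(=O)CCCCCCCCC(OS(C)(=O)=O)C[N+](=O)[O-] | intermediate
17 | methyl (E)‑11‑nitroundec‑10‑enoate | COC(=O)CCCCCCCC/C=C/[N+](=O)[O-] | intermediate
18 | methyl 9‑{2‑[5‑(9‑methoxy‑9‑oxononyl)‑6‑nitro‑2,3‑bis(trimethylsilyloxy)cyclohex‑2‑en‑1‑yl]‑4,5‑dimethoxyphenyl}nonanoate (racemic; chain and nitro trans, relative configuration drawn; aryl‑bearing carbon a mixture) | COC(=O)CCCCCCCC[C@@H]1CC(O[Si](C)(C)C)=C(O[Si](C)(C)C)C(c2cc(OC)c(OC)cc2CCCCCCCCC(=O)OC)[C@H]1[N+](=O)[O-] | intermediate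
19 | methyl 9‑{2‑[5‑(9‑methoxy‑9‑oxononyl)‑6‑nitro‑2,3‑dioxocyclohexyl]‑4,5‑dimethoxyphenyl}nonanoate (racemic; chain and nitro trans, relative configuration drawn; aryl‑bearing carbon a mixture) | COC(=O)CCCCCCCC[C@@H]1CC(=O)C(=O)C(c2cc(OC)c(OC)cc2CCCCCCCCC(=O)OC)[C@H]1[N+](=O)[O-] | intermediate
20 | methyl 9‑{2‑[2,3‑dihydroxy‑5‑(9‑methoxy‑9‑oxononyl)phenyl]‑4,5‑dimethoxyphenyl}nonanoate | COC(=O)CCCCCCCCc1cc(O)c(O)c(-c2cc(OC)c(OC)cc2CCCCCCCCC(=O)OC)c1 | intermediate
21 | methyl 9‑{2‑[2,3‑dimethoxy‑5‑(9‑methoxy‑9‑oxononyl)phenyl]‑4,5‑dimethoxyphenyl}nonanoate | COC(=O)CCCCCCCCc1cc(OC)c(OC)c(-c2cc(OC)c(OC)cc2CCCCCCCCC(=O)OC)c1 | intermediate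
22 | 9‑{2‑[2,3‑dimethoxy‑5‑{9‑[methoxy(methyl)amino]‑9‑oxononyl}phenyl]‑4,5‑dimethoxyphenyl}‑N‑methoxy‑N‑methylnonanamide | CON(C)C(=O)CCCCCCCCc1cc(OC)c(OC)c(-c2cc(OC)c(OC)cc2CCCCCCCCC(=O)N(C)OC)c1 | intermediate
23 | 1,3‑dimethoxybenzene | COc1cccc(OC)c1 | starting material
24 | 2,6‑dimethoxyphenyllithium | [Li]c1c(OC)cccc1OC | intermediate
25 | 9‑{2‑[5‑[9‑(2,6‑dimethoxyphenyl)‑9‑oxononyl]‑2,3‑dimethoxyphenyl]‑4,5‑dimethoxyphenyl}‑1‑(2,6‑dimethoxyphenyl)nonan‑1‑one | COc1cccc(OC)c1C(=O)CCCCCCCCc1cc(OC)c(OC)c(-c2cc(OC)c(OC)cc2CCCCCCCCC(=O)c2c(OC)cccc2OC)c1 | intermediate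
26 | 9‑{2‑[5‑[9‑(2,6‑dihydroxyphenyl)‑9‑oxononyl]‑2,3‑dihydroxyphenyl]‑4,5‑dihydroxyphenyl}‑1‑(2,6‑dihydroxyphenyl)nonan‑1‑one | O=C(CCCCCCCCc1cc(O)c(O)c(-c2cc(O)c(O)cc2CCCCCCCCC(=O)c2c(O)cccc2O)c1)c1c(O)cccc1O | target

## Step count and least certain steps

Total: 14 steps. Longest linear sequence: 11 steps (steps 1–6, then 10–14). The nitroalkene branch (steps 7–9) joins at step 10.

**Step 10 (key step).** The most likely failure is a slow cycloaddition. The diene terminus that carries ring B is hindered and the s‑cis conformer is crowded, so at 110 °C stepwise addition of the enol ether terminus to the nitroalkene with silyl transfer to the nitronate, or use of the nitroalkene as a heterodiene, can compete with ring closure. Loss of regiocontrol is the second concern, because the aryl group of 10 is twisted and its electronic bias is weakened. In the oxidation stage, attack of DDQ at the benzylic positions of ring B instead of at the enediol ether would lower the return.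

The fallback gives up the ring construction and forms the biaryl bond by Suzuki–Miyaura coupling. It sets out from bromide 6 and ylide 4 and comes back at diester 21:
- Bromide 6 is borylated (B2pin2, Pd(dppf)Cl2, KOAc, dioxane, 90 °C) to methyl 9‑[4,5‑dimethoxy‑2‑(4,4,5,5‑tetramethyl‑1,3,2‑dioxaborolan‑2‑yl)phenyl]nonanoate F1.
- Ylide 4 is condensed with commercial 3‑bromo‑4,5‑dimethoxybenzaldehyde F2 to methyl (Z)‑9‑(3‑bromo‑4,5‑dimethoxyphenyl)non‑8‑enoate F3.
- Hydrogenation of F3 as in step 3 gives methyl 9‑(3‑bromo‑4,5‑dimethoxyphenyl)nonanoate F4.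
- Coupling of F1 with F4 (Pd(OAc)2, SPhos, K3PO4, PhMe/H2O) gives 21.

**Step 6.** The second enolisation (of the methyl ketone) may stay incomplete, some E enol ether may form and would be inert in step 10, and the crude bis‑trimethylsilyl diene may hydrolyse on handling because it cannot be chromatographed.

The fallback builds the diene in two controlled stages. It sets out from 9 and comes back at 20:
- The strongly enolised dione 9 is O‑silylated with TBSCl and imidazole in DMF to methyl 9‑{2‑[(Z)‑2‑(tert‑butyldimethylsilyloxy)‑3‑oxobut‑1‑en‑1‑yl]‑4,5‑dimethoxyphenyl}nonanoate F5, which is stable to chromatography, so the Z isomer can be purified.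
- Kinetic deprotonation of the methyl ketone of F5 (LiN(SiMe3)2, TMSCl, THF, −78 °C) gives methyl 9‑{2‑[(Z)‑2‑(tert‑butyldimethylsilyloxy)‑3‑(trimethylsilyloxy)buta‑1,3‑dien‑1‑yl]‑4,5‑dimethoxyphenyl}nonanoate F6.
- F6 is taken through the conditions of step 10, with Bu4NF added before the acidic work‑up. It passes through the mixed‑silyl cycloadduct methyl 9‑{2‑[2‑(tert‑butyldimethylsilyloxy)‑5‑(9‑methoxy‑9‑oxononyl)‑6‑nitro‑3‑(trimethylsilyloxy)cyclohex‑2‑en‑1‑yl]‑4,5‑dimethoxyphenyl}nonanoate F7 and diketone 19 to catechol 20.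

**Step 4.** Oxidative addition to the electron‑rich, ortho‑substituted bromide may be slow, and the more acidic benzylic position of product 8 may be arylated a second time. Ester condensation under the basic conditions is a lesser concern.

The fallback installs the four‑carbon unit without an enolate. It sets out from 6 and comes back at 9:
- Heck reaction of 6 with but‑3‑en‑2‑ol F8 (Pd(OAc)2, Bu4NCl, NaHCO3, DMF, 90 °C), with migration of the double bond to the carbinol, gives methyl 9‑[4,5‑dimethoxy‑2‑(3‑oxobutyl)phenyl]nonanoate F9.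
- Acid‑catalysed nitrosation at the methylene next to the carbonyl (isoamyl nitrite, HCl, Et2O) gives methyl 9‑{2‑[2‑(hydroxyimino)‑3‑oxobutyl]‑4,5‑dimethoxyphenyl}nonanoate F10.
- Transoximation of F10 to aqueous formaldehyde under acid releases dione 9.

**Step 13.** The doubly ortho‑substituted aryllithium may act as a base instead of a nucleophile. It could deprotonate the amide at the α‑carbon or attack the N‑methoxy group, which leads to loss of formaldehyde, and the second amide may react incompletely.

The fallback replaces the amide electrophile by an aldehyde. It sets out from 22 and comes back at 25: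
- Reduction of 22 with iBu2AlH (THF, −78 °C) gives 9‑{2‑[2,3‑dimethoxy‑5‑(9‑oxononyl)phenyl]‑4,5‑dimethoxyphenyl}nonanal F11.
- Addition of 24 at −78 °C gives 9‑{2‑[5‑[9‑(2,6‑dimethoxyphenyl)‑9‑hydroxynonyl]‑2,3‑dimethoxyphenyl]‑4,5‑dimethoxyphenyl}‑1‑(2,6‑dimethoxyphenyl)nonan‑1‑ol F12 as a mixture of diastereomers.
- Oxidation of F12 with Dess–Martin periodinane gives 25.

## Further compounds

F1 | step 10 | methyl 9‑[4,5‑dimethoxy‑2‑(4,4,5,5‑tetramethyl‑1,3,2‑dioxaborolan‑2‑yl)phenyl]nonanoate | COC(=O)CCCCCCCCc1cc(OC)c(OC)cc1B1OC(C)(C)C(C)(C)O1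
F2 | step 10 | 3‑bromo‑4,5‑dimethoxybenzaldehyde | COc1cc(C=O)cc(Br)c1OC
F3 | step 10 | methyl (Z)‑9‑(3‑bromo‑4,5‑dimethoxyphenyl)non‑8‑enoate | COC(=O)CCCCCC/C=C\c1cc(Br)c(OC)c(OC)c1
F4 | step 10 | methyl 9‑(3‑bromo‑4,5‑dimethoxyphenyl)nonanoate | COC(=O)CCCCCCCCc1cc(Br)c(OC)c(OC)c1
F5 | step 6 | methyl 9‑{2‑[(Z)‑2‑(tert‑butyldimethylsilyloxy)‑3‑oxobut‑1‑en‑1‑yl]‑4,5‑dimethoxyphenyl}nonanoate | COC(=O)CCCCCCCCc1cc(OC)c(OC)cc1/C=C(\O[Si](C)(C)C(C)(C)C)C(C)=O
F6 | step 6 | methyl 9‑{2‑[(Z)‑2‑(tert‑butyldimethylsilyloxy)‑3‑(trimethylsilyloxy)buta‑1,3‑dien‑1‑yl]‑4,5‑dimethoxyphenyl}nonanoate | COC(=O)CCCCCCCCc1cc(OC)c(OC)cc1/C=C(\O[Si](C)(C)C(C)(C)C)C(=C)O[Si](C)(C)C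
F7 | step 6 | methyl 9‑{2‑[2‑(tert‑butyldimethylsilyloxy)‑5‑(9‑methoxy‑9‑oxononyl)‑6‑nitro‑3‑(trimethylsilyloxy)cyclohex‑2‑en‑1‑yl]‑4,5‑dimethoxyphenyl}nonanoate (racemic; chain and nitro trans) | COC(=O)CCCCCCCC[C@@H]1CC(O[Si](C)(C)C)=C(O[Si](C)(C)C(C)(C)C)C(c2cc(OC)c(OC)cc2CCCCCCCCC(=O)OC)[C@H]1[N+](=O)[O-]
F8 | step 4 | but‑3‑en‑2‑ol (racemic) | C=CC(C)O
F9 | step 4 | methyl 9‑[4,5‑dimethoxy‑2‑(3‑oxobutyl)phenyl]nonanoate | COC(=O)CCCCCCCCc1cc(OC)c(OC)cc1CCC(C)=O
F10 | step 4 | methyl 9‑{2‑[2‑(hydroxyimino)‑3‑oxobutyl]‑4,5‑dimethoxyphenyl}nonanoate (oxime geometry not defined) | COC(=O)CCCCCCCCc1cc(OC)c(OC)cc1CC(=NO)C(C)=O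
F11 | step 13 | 9‑{2‑[2,3‑dimethoxy‑5‑(9‑oxononyl)phenyl]‑4,5‑dimethoxyphenyl}nonanal | O=CCCCCCCCCc1cc(OC)c(OC)c(-c2cc(OC)c(OC)cc2CCCCCCCCC=O)c1
F12 | step 13 | 9‑{2‑[5‑[9‑(2,6‑dimethoxyphenyl)‑9‑hydroxynonyl]‑2,3‑dimethoxyphenyl]‑4,5‑dimethoxyphenyl}‑1‑(2,6‑dimethoxyphenyl)nonan‑1‑ol (mixture of diastereomers) | COc1cccc(OC)c1C(O)CCCCCCCCc1cc(OC)c(OC)c(-c2cc(OC)c(OC)cc2CCCCCCCCC(O)c2c(OC)cccc2OC)c1
A1 | alternative 1 | 4‑methoxy‑2‑(oct‑7‑en‑1‑yl)‑8,9‑bis(4,4,5,5‑tetramethyl‑1,3,2‑dioxaborolan‑2‑yl)‑6H‑benzo[c]chromen‑6‑one | C=CCCCCCCc1cc(OC)c2OC(=O)c3cc(B4OC(C)(C)C(C)(C)O4)c(B4OC(C)(C)C(C)(C)O4)cc3-c2c1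
A2 | alternative 1 | 2‑ethynyl‑6‑methoxy‑4‑(oct‑7‑en‑1‑yl)phenyl prop‑2‑ynoate | C=CCCCCCCc1cc(OC)c(OC(=O)C#C)c(C#C)c1
A3 | alternative 1 | 1,2‑bis(4,4,5,5‑tetramethyl‑1,3,2‑dioxaborolan‑2‑yl)ethyne | CC1(C)OB(C#CB2OC(C)(C)C(C)(C)O2)OC1(C)C
A4 | alternative 2 | 3‑[4,5‑dimethoxy‑2‑(oct‑7‑en‑1‑yl)phenyl]‑5‑(oct‑7‑en‑1‑yl)‑1,2‑bis(trimethylsilyloxy)cyclohex‑1‑ene (diastereomer mixture) | C[Si](C)(C)OC1=C(O[Si](C)(C)C)C(c2cc(OC)c(OC)cc2CCCCCCC=C)CC(CCCCCCC=C)C1
A5 | alternative 2 | dimethyl 2‑[4,5‑dimethoxy‑2‑(oct‑7‑en‑1‑yl)phenyl]‑4‑(oct‑7‑en‑1‑yl)hexanedioate (diastereomer mixture) | COC(=O)CC(CCCCCCC=C)CC(C(=O)OC)c1cc(OC)c(OC)cc1CCCCCCC=C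
A6 | alternative 3 | 1‑(2,6‑dimethoxyphenyl)‑9‑{6‑[8‑(2,6‑dimethoxyphenyl)‑8‑oxooctyl]‑4,8,9‑trimethoxy‑6H‑benzo[c]chromen‑2‑yl}nonan‑1‑one (racemic) | COc1cc(CCCCCCCCC(=O)c4c(OC)cccc4OC)cc2-c3cc(OC)c(OC)cc3C(CCCCCCCC(=O)c3c(OC)cccc3OC)Oc12
A7 | alternative 3 | 9‑[3‑(3,4‑dimethoxyphenyl)‑4‑hydroxy‑5‑methoxyphenyl]‑1‑(2,6‑dimethoxyphenyl)nonan‑1‑one | COc1cc(CCCCCCCCC(=O)c2c(OC)cccc2OC)cc(-c2ccc(OC)c(OC)c2)c1O
A8 | alternative 3 | 9‑(2,6‑dimethoxyphenyl)‑9‑oxononanal | O=CCCCCCCCC(=O)c1c(OC)cccc1OC
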